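## Structural features

Psidial A is a tetracycle. A chroman (pyran ring fused to a fully substituted diformylphloroglucinol ring) shares its C4–C5 bond with a nine-membered carbocycle, and that carbocycle is fused through C1–C9 to a gem-dimethylcyclobutane and carries an exocyclic C8=C13 methylene. The five stereocentres fall into two clusters. One is the contiguous triad C1′ (CHPh), C5 and the quaternary C4 (O, CH3) on the pyran, where the phenyl group and C6 are cis and the C3 arm on C4 is trans to both. The other is the trans pair C1/C9 on the cyclobutane, with the configuration antipodal to (−)-β-caryophyllene. The clusters are insulated from each other by the C2–C3 and C6–C7–C8 bridges, so each has to be set in the absolute sense on its own. The fragile groups are the two aryl aldehydes ortho to phenols, the 1,1-disubstituted alkene next to a cyclobutane (sensitive to acid, hydrogenation and to radical or cationic character at the neighbouring carbons), and the tertiary alkyl aryl ether at C4. The real difficulties are the enantiopure trans-cyclobutane with two different carbon arms, the quaternary C4 with its two neighbours, and the nine-membered ring. The key step uses the fact that the cyclobutane CH2 (C10) sits next to the quaternary C11. A carbonyl inserted between C10 and C11 gives an unstrained 2,2-dimethylcyclopentanone in which C10 is the only enolisable carbon, so C1 and C9 can be set trans before any strain exists and only C11 can migrate when the ring is contracted.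

## Logic of the disconnections

35 to 33: the two aryl–CHO bonds are cut first. The aldehydes are the most sensitive groups, and the two carbons that bear them are the only free ring positions, each activated by all three oxygens. This removes electrophilic carbonyls from every earlier step; the forward double formylation must spare C8=C13 and the C4–O bond.

33 to 32: a phenylsulfonyl group is added at C6 and both phenols become benzyl ethers. The sulfone is the carbanion anchor for ring closure, and benzyl (not methyl) ethers are chosen so that one electron-transfer step removes all three auxiliaries. The forward step must not reduce the alkene or cleave the tertiary aryl ether.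

32 to 31: the C6–C7 bond is cut. It is the one ring bond flanked by a carbanion-stabilising site (C6) and an allylic electrophile (C7). Because C7 and C13 are the two termini of a 2-substituted allyl unit, direct and allylic displacement give the same ring. The nine-membered ring becomes a chain between two rigid, stereodefined anchors; the forward step has to win against oligomerisation.

31 to 30 to 29: the bromide is traced to the alcohol and to the silyl ether that has protected C7–O since the beginning. These are functional-group changes only.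

29 to 27: a carbonyl is added at C2. It makes C3 a nucleophile for the union and avoids a C2–C3 multiple bond, which would later need hydrogenation in the presence of C8=C13. The demand is a deoxygenation at C2 that creates neither a radical nor a cation next to the cyclobutane.

27 to 16 + 25: the C3–C4 bond is cut. C4 is a ketal carbon and therefore a latent oxocarbenium ion, and the cut divides the molecule into the chroman and cyclobutane halves. The forward addition must create the quaternary centre on the face anti to both neighbouring substituents.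

25 to 24: the C4–OMe and C5–H bonds are removed, giving the endocyclic aryl enol ether. C5 is thereby left open until the last moment and is set by protonation anti to the C1′ phenyl group, so no earlier step has to control it.

24 to 22: the C4 methyl carbon is cut back to a lactone carbonyl (methylenation, then double-bond migration). 22 to 21 to 20: the sulfone is traced to the sulfide, and the C5–C6 bond is cut to a lactone enolate and a one-carbon electrophile.

20 to 18 + 19: the C1′–phenyl bond is cut by retro-conjugate addition to a coumarin. This is the only stereodefining event of the chroman half that needs a chiral catalyst. 18 to 17: the two benzyl ethers are removed.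

16 to 14: the C2–C3 bond is cut (the methyl of the ketone), leaving the ester that has been the C2 carbon since the start.

14 to 12: a carboxyl group is put back on C10. It is the residue of the carbonyl used for the contraction and is excised by radical decarboxylation.

12 to 10 (key): the C10–C11 bond is cut and a carbonyl is re-inserted between the two carbons, giving a diazo cyclopentanone. The strained ring is exchanged for an unstrained one in which C1 and C9 are already trans; the forward step needs clean migration of C11.

10 to 8: the diazo group is removed from C10. 8 to 3 + 6: the C8–C9 bond is cut as a catalytic asymmetric conjugate addition of an alkenyl boronate to a cyclic enoate; C9 is set by the catalyst and C1 by equilibration.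

3 to 2 to 1: the ester carbon is removed by retro-carbonylation to an enol triflate of a symmetrical dione. 6 to 5 to 4: the boronate is traced to the vinyl bromide and the free allylic alcohol.

## Other disconnections considered

Alternative 1: The cut is C4–C5, the bond common to the pyran and the nine-membered ring, together with C1′–H. In the forward step the aryl enol ether of the thirteen-membered macrocycle A1 is protonated to an oxocarbenium ion at C4. The C5=C1′ diarylalkene attacks it across the ring (transannular Prins closure), and a silane reduces the diarylmethyl cation at C1′ to give A2. In its favour, two rings and three stereocentres arise in one operation, and the nine-membered ring is never closed end to end. On ring-strain management it is better than the chosen plan, whose step 20 is a direct medium-ring closure. Against it, all three new centres depend on the conformation of a flexible macrocycle, which is hard to predict. C8 must travel as a ketal because of the acid and be methylenated late next to the epimerisable C9, and A1 needs an aryl vinyl ether and a macrocyclisation of its own. Both plans need the same enantiopure trans-cyclobutane, which could be drawn from 14, so they are equal on that point. Mechanistically this is a cation cascade, whereas the chosen plan sets C1′, C5 and C4 in three separate events. Step economy after fragment union is better here; economy before it is worse.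

Alternative 2: The cut is C5–C6 with reconnection of C3 to C8, which traces the nine-membered ring to the bicyclo[3.2.0]heptanol A3 (drawn with the two alkenyl groups cis and an E alkene; the geometry would have to be matched to the C5 configuration wanted). In the forward step the potassium alkoxide of A3 undergoes an anionic oxy-Cope shift: C5–C6 forms, C3–C8 breaks, and the enolate is protonated to the cis-fused cyclononenone A4. In its favour, the medium ring is made by a concerted four-carbon ring expansion and not by cyclisation, and the gem-dimethylcyclobutane can come from a single [2+2] photocycloaddition. On both points it is better than the chosen plan, which spends eight steps to reach 14. Against it, the photoadduct is racemic, so absolute control needs a resolution or a different entry. A4 is cis-fused and needs epimerisation at C9. The whole chroman (quaternary C4, C1′, the aryl ring) still has to be built onto a flexible cyclononene, where facial control is uncertain. The chosen plan is longer for the carbocycle but controls every centre by catalyst or by a rigid six-membered ring.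

Alternative 3: The cut is C2=C3, leaving the chroman and the cyclobutane as two finished anchors joined through C5–C6–C7–C8(=O)–C9. In the forward step the vinyl groups on C4 and C1 of the diene A5 undergo ring-closing metathesis with the second-generation Hoveyda–Grubbs catalyst to give the Z-cyclononenone A6. In its favour, both stereo-clusters are complete before ring closure, which makes it equal to the chosen plan on that point. The closure is catalytic and neutral. Because C8 is a ketone, the later saturation of C2=C3 has no competing alkene; this matches the chosen plan, which never makes C2–C3 unsaturated. Against it, nine-membered metathesis competes with dimerisation, A5 needs a vinyl-bearing quaternary C4 and a separate C–C bond construction for the keto tether, and C8 must be methylenated late at a hindered ketone beside the epimerisable C9. The step count is comparable; the chosen plan avoids the two late adjustments (hydrogenation, methylenation) at the cost of a sulfone removal.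

Key step: step 7

Remarks on the chemistry:
- Atom labels C1–C13 and C1′ are those of the target in caryophyllane numbering (C1 and C9 cyclobutane CH, C10 cyclobutane CH2, C11 CMe2, C8=C13 methylene, C4 the oxygen-bearing quaternary carbon, C5 its CH neighbour, C1′ the CHPh carbon).
- The C10 configuration of 12 and 13 is drawn trans to the C9 arm; either epimer serves, because step 8 erases it.
- The ligand antipode in step 11 is assigned by analogy with simpler acceptors; if the sense proves opposite, the antipodal ligand is used.

## Steps

Step 1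
Reactants: 1 2,2-dimethylcyclopentane-1,3-dione
Product: 2 5,5-dimethyl-4-oxocyclopent-1-en-1-yl trifluoromethanesulfonate
Conditions: Tf2O (1.05 equiv), 2,6-di-tert-butyl-4-methylpyridine, CH2Cl2, 0 → 23 °C
Reagents that add atoms: trifluoromethanesulfonic anhydride, O=S(=O)(OS(=O)(=O)C(F)(F)F)C(F)(F)F
Why: Enol triflate formation by O-sulfonylation of the ketone enol with a hindered pyridine base; the carbon between the carbonyls is quaternary and the two carbonyls are equivalent, so one equivalent of anhydride should stop at the single mono-triflate.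

Step 2
Reactants: 2 5,5-dimethyl-4-oxocyclopent-1-en-1-yl trifluoromethanesulfonate
Product: 3 methyl 5,5-dimethyl-4-oxocyclopent-1-ene-1-carboxylate
Conditions: Pd(OAc)2 (5 mol%), 1,3-bis(diphenylphosphino)propane, CO (1 atm), MeOH, Et3N, DMF, 60 °C
Reagents that add atoms: carbon monoxide, [C-]#[O+]; methanol, CO
Why: Palladium-catalysed methoxycarbonylation of an alkenyl triflate (oxidative addition to zerovalent palladium, CO insertion, methanolysis of the acylpalladium); the ketone is a spectator and the new ester carbon is C2.

Step 3
Reactants: 4 2-bromoprop-2-en-1-ol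
Product: 5 [(2-bromoprop-2-en-1-yl)oxy](tert-butyl)dimethylsilane
Conditions: TBSCl, imidazole, CH2Cl2, 23 °C
Reagents that add atoms: tert-butyldimethylsilyl chloride, C[Si](C)(Cl)C(C)(C)C
Why: Silylation of a primary allylic alcohol; the vinyl bromide is inert.

Step 4
Reactants: 5 [(2-bromoprop-2-en-1-yl)oxy](tert-butyl)dimethylsilane
Product: 6 tert-butyldimethyl{[2-(4,4,5,5-tetramethyl-1,3,2-dioxaborolan-2-yl)prop-2-en-1-yl]oxy}silane
Conditions: B2pin2, PdCl2(PPh3)2 (3 mol%), PPh3, KOPh, toluene, 50 °C
Reagents that add atoms: bis(pinacolato)diboron, CC1(C)OB(OC1(C)C)B1OC(C)(C)C(C)(C)O1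
Why: Miyaura borylation of a 1-alkenyl bromide; the weak phenoxide base suppresses Suzuki homocoupling and leaves the silyl ether alone.

Step 5
Reactants: 3 methyl 5,5-dimethyl-4-oxocyclopent-1-ene-1-carboxylate; 6 tert-butyldimethyl{[2-(4,4,5,5-tetramethyl-1,3,2-dioxaborolan-2-yl)prop-2-en-1-yl]oxy}silane
Product: 8 methyl (1S,5R)-5-[3-[(tert-butyldimethylsilyl)oxy]prop-1-en-2-yl]-2,2-dimethyl-3-oxocyclopentane-1-carboxylate, via cis keto ester 7 (not isolated)
Conditions: Rh(acac)(C2H4)2 (5 mol%), 2,5-diphenylbicyclo[2.2.2]octa-2,5-diene (6 mol%, the enantiomer that delivers the 5R adduct), KOH (0.5 equiv), 1,4-dioxane/H2O 10:1, 50 °C; then NaOMe (0.3 equiv), MeOH, 23 °C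
Reagents that add atoms: none
Why: Hayashi–Miyaura 1,4-addition: the alkenylrhodium from B-to-Rh transmetallation inserts the enoate, the chiral diene selects the face at C9 (5R), and water cleaves the rhodium enolate; methoxide then equilibrates the ester-bearing C1 to the trans isomer (1S), in which the two substituents avoid each other on the unstrained ring.

Step 6
Reactants: 8 methyl (1S,5R)-5-[3-[(tert-butyldimethylsilyl)oxy]prop-1-en-2-yl]-2,2-dimethyl-3-oxocyclopentane-1-carboxylate
Product: 10 methyl (1S,5R)-5-[3-[(tert-butyldimethylsilyl)oxy]prop-1-en-2-yl]-4-diazo-2,2-dimethyl-3-oxocyclopentane-1-carboxylate, via trifluoroacetyl ketone 9 (not isolated)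
Conditions: LiN(SiMe3)2, THF, −78 °C; CF3CO2CH2CF3; then 4-acetamidobenzenesulfonyl azide, Et3N, H2O, MeCN, 23 °C
Reagents that add atoms: 4-acetamidobenzenesulfonyl azide, CC(=O)Nc1ccc(cc1)S(=O)(=O)N=[N+]=[N-]
Why: Regitz diazo transfer in its detrifluoroacetylative form: C10 is the only enolisable ketone position (C11 is quaternary), its kinetic lithium enolate is trifluoroacetylated, and the 1,3-dicarbonyl accepts N2 from the sulfonyl azide with loss of the trifluoroacetyl group as the sulfonamide; the ester α-hydrogen at C1 is not removed at −78 °C, so C1 and C9 are kept.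

Step 7
Reactants: 10 methyl (1S,5R)-5-[3-[(tert-butyldimethylsilyl)oxy]prop-1-en-2-yl]-4-diazo-2,2-dimethyl-3-oxocyclopentane-1-carboxylate
Product: 12 (1R,3S,4R)-4-[3-[(tert-butyldimethylsilyl)oxy]prop-1-en-2-yl]-3-(methoxycarbonyl)-2,2-dimethylcyclobutane-1-carboxylic acid, via ketene 11 (not isolated)
Conditions: hν (365 nm LEDs or Hg lamp through Pyrex), 1,4-dioxane/H2O 5:1, 20 °C
Reagents that add atoms: water, O
Why: Excitation of the diazo ketone, held s-cis by the ring, expels N2 while the C11–C(O) bond migrates to C10, giving ketene 11 with the new C10–C11 bond; water adds to the ketene and the enediol tautomerises to acid 12. The closest known reaction type is the photochemical Wolff ring contraction of cyclic 2-diazo ketones to the next lower cycloalkanecarboxylic acids. The four-membered ring is closed by a 1,2-shift ring contraction and not by a cyclisation, so no ring-closure geometry rule applies, and the strain is paid for by loss of N2. No lasting stereocentre is created: C10 is set when the ketene hydrate is protonated (expected trans to the C9 arm) and is removed in step 8. Regioselectivity is structural, because the diazo group can only sit on C10 and the only other substituent of the carbonyl carbon is C11, so only C11 can migrate. C1 and C9 take no part and the medium is neutral at ambient temperature, so the trans relation from step 5 should be carried into the cyclobutane unchanged. The step also needs rearrangement to win over 1,2-hydrogen shift from C9 and over O–H insertion; the enforced s-cis geometry favours the concerted shift, and light above 300 nm is absorbed only by the diazo ketone.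

Step 8
Reactants: 12 (1R,3S,4R)-4-[3-[(tert-butyldimethylsilyl)oxy]prop-1-en-2-yl]-3-(methoxycarbonyl)-2,2-dimethylcyclobutane-1-carboxylic acid
Product: 14 methyl (1S,4R)-4-[3-[(tert-butyldimethylsilyl)oxy]prop-1-en-2-yl]-2,2-dimethylcyclobutane-1-carboxylate, via Barton ester 13 (not isolated)
Conditions: N-hydroxypyridine-2-thione, N,N'-dicyclohexylcarbodiimide, DMAP (cat.), CH2Cl2, 0 → 23 °C, dark; then t-BuSH (10 equiv), hν (tungsten lamp), 23 °C
Reagents that add atoms: none
Why: Barton decarboxylation: the thiohydroxamate ester fragments under visible light to CO2 and the C10 cyclobutyl radical, which should abstract hydrogen from the thiol far faster than it can open the ring; C10 becomes CH2 and the methyl ester and alkene are spectators.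

Step 9
Reactants: 14 methyl (1S,4R)-4-[3-[(tert-butyldimethylsilyl)oxy]prop-1-en-2-yl]-2,2-dimethylcyclobutane-1-carboxylate
Product: 16 1-[(1S,4R)-4-[3-[(tert-butyldimethylsilyl)oxy]prop-1-en-2-yl]-2,2-dimethylcyclobutyl]ethan-1-one, via silyl ketone 15 (not isolated)
Conditions: Me3SiCH2Li (2.5 equiv), pentane/THF, 0 → 23 °C; then MeOH, 23 °C
Reagents that add atoms: (trimethylsilyl)methyllithium, [Li]C[Si](C)(C)C
Why: Addition of the silylmethyllithium to the ester gives the α-silyl ketone, which the second equivalent deprotonates at once and so protects from over-addition; methanolysis then removes silicon (a known one-flask ester-to-methyl-ketone conversion), and C1 is not enolised because the acidic site is the silylated CH2.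

Step 10
Reactants: 17 5,7-dihydroxy-2H-chromen-2-one
Product: 18 5,7-bis(benzyloxy)-2H-chromen-2-one
Conditions: BnBr (2.4 equiv), K2CO3, DMF, 60 °C
Reagents that add atoms: benzyl bromide, BrCc1ccccc1
Why: Williamson etherification of both phenols; benzyl is chosen so that the ethers leave together with the sulfone in step 21.

Step 11
Reactants: 18 5,7-bis(benzyloxy)-2H-chromen-2-one; 19 phenylboronic acid
Product: 20 (4R)-5,7-bis(benzyloxy)-4-phenylchroman-2-one
Conditions: Rh(acac)(C2H4)2 (3 mol%), (R)-SEGPHOS (3.3 mol%), 1,4-dioxane/H2O 10:1, 60 °C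
Reagents that add atoms: none
Why: Hayashi–Miyaura 1,4-arylation of a coumarin: phenylrhodium adds to C4 of the lactone under control of the bisphosphine, which sets C1′ as R, and water protonates the rhodium enolate.

Step 12
Reactants: 20 (4R)-5,7-bis(benzyloxy)-4-phenylchroman-2-one
Product: 21 (3S,4R)-5,7-bis(benzyloxy)-4-phenyl-3-[(phenylsulfanyl)methyl]chroman-2-one
Conditions: LiN(SiMe3)2, THF, −78 °C; PhSCH2Cl, n-Bu4NI (10 mol%), DMPU, −78 → 0 °C
Reagents that add atoms: chloromethyl phenyl sulfide, ClCSc1ccccc1
Why: Lactone enolate alkylation (iodide-catalysed SN2 on the α-chloro sulfide), expected anti to the C4 phenyl group; the new centre does not matter because it is erased in step 14, and the added carbon is C6.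

Step 13
Reactants: 21 (3S,4R)-5,7-bis(benzyloxy)-4-phenyl-3-[(phenylsulfanyl)methyl]chroman-2-one
Product: 22 (3S,4R)-5,7-bis(benzyloxy)-4-phenyl-3-[(phenylsulfonyl)methyl]chroman-2-one
Conditions: mCPBA (2.2 equiv), CH2Cl2, 0 → 23 °C
Reagents that add atoms: 3-chloroperoxybenzoic acid, OOC(=O)c1cccc(Cl)c1
Why: Sulfide-to-sulfone oxidation with a peracid, done here because the arene is deactivated as an aryl ester and no alkene is yet present.

Step 14
Reactants: 22 (3S,4R)-5,7-bis(benzyloxy)-4-phenyl-3-[(phenylsulfonyl)methyl]chroman-2-one
Product: 24 (4R)-5,7-bis(benzyloxy)-2-methyl-4-phenyl-3-[(phenylsulfonyl)methyl]-4H-chromene, via exocyclic enol ether 23 (not isolated)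
Conditions: (C5H5)2Ti(CH3)2 (2.5 equiv), toluene, 70 °C, dark; filter; then PPTS (5 mol%), CH2Cl2, 23 °C
Reagents that add atoms: dimethyltitanocene, [CH3-].[CH3-].[Ti+4].c1cc[cH-]c1.c1cc[cH-]c1
Why: Petasis methylenation of the lactone carbonyl (non-basic, so the β-sulfonyl lactone should not eliminate sulfinate), then acid-catalysed migration of the exocyclic double bond into the ring to the more substituted aryl enol ether; this erases C5 on purpose and turns the lactone carbon into C4 with its methyl group.

Step 15
Reactants: 24 (4R)-5,7-bis(benzyloxy)-2-methyl-4-phenyl-3-[(phenylsulfonyl)methyl]-4H-chromene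
Product: 25 (3R,4R)-5,7-bis(benzyloxy)-2-methoxy-2-methyl-4-phenyl-3-[(phenylsulfonyl)methyl]chromane (both C2 anomers)
Conditions: MeOH/CH2Cl2, PPTS (5 mol%), 0 °C
Reagents that add atoms: methanol, CO
Why: Acid-catalysed Markovnikov addition of methanol to the enol ether: protonation at C5 should occur axially on the face opposite the C1′ phenyl group (held pseudoaxial by the peri benzyloxy group), which places the sulfonylmethyl arm cis to phenyl (3R), and methanol captures the oxocarbenium ion.

Step 16
Reactants: 16 1-[(1S,4R)-4-[3-[(tert-butyldimethylsilyl)oxy]prop-1-en-2-yl]-2,2-dimethylcyclobutyl]ethan-1-one; 25 (3R,4R)-5,7-bis(benzyloxy)-2-methoxy-2-methyl-4-phenyl-3-[(phenylsulfonyl)methyl]chromane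
Product: 27 2-[(2S,3R,4R)-5,7-bis(benzyloxy)-2-methyl-4-phenyl-3-[(phenylsulfonyl)methyl]chroman-2-yl]-1-[(1S,4R)-4-[3-[(tert-butyldimethylsilyl)oxy]prop-1-en-2-yl]-2,2-dimethylcyclobutyl]ethan-1-one, via silyl enol ether 26 (not isolated)
Conditions: 16, LiN(i-Pr)2, Me3SiCl, THF, −78 °C; pentane, filter; then 25, Me3SiOTf (0.2 equiv), CH2Cl2, −78 °C
Reagents that add atoms: none
Why: Mukaiyama-type addition of a silyl enol ether to a ketal-derived oxocarbenium ion: kinetic enolisation of the methyl group gives 26, the silyl triflate ionises 25, and C3 attacks C4 on the one open face, anti to both the C5 sulfonylmethyl arm and the C1′ phenyl group (which are cis), so the quaternary centre is formed as 2S; the low temperature suppresses proton loss from the cation and the unactivated alkene is far less nucleophilic than the enol ether.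

Step 17
Reactants: 27 2-[(2S,3R,4R)-5,7-bis(benzyloxy)-2-methyl-4-phenyl-3-[(phenylsulfonyl)methyl]chroman-2-yl]-1-[(1S,4R)-4-[3-[(tert-butyldimethylsilyl)oxy]prop-1-en-2-yl]-2,2-dimethylcyclobutyl]ethan-1-one
Product: 29 (2S,3R,4R)-5,7-bis(benzyloxy)-2-[2-[(1S,4R)-4-[3-[(tert-butyldimethylsilyl)oxy]prop-1-en-2-yl]-2,2-dimethylcyclobutyl]ethyl]-2-methyl-4-phenyl-3-[(phenylsulfonyl)methyl]chromane, via tosylhydrazone 28 (not isolated)
Conditions: TsNHNH2, EtOH, 50 °C; concentrate; catecholborane, CHCl3, 0 → 23 °C; then NaOAc·3H2O, 60 °C
Reagents that add atoms: none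
Why: Caglioti-type deoxygenation: the tosylhydrazone is reduced at C=N by catecholborane and acetate triggers loss of sulfinate and N2, leaving CH2 at C2 with no radical or cation next to the cyclobutane; alkene, sulfone, silyl ether and benzyl ethers are inert.

Step 18
Reactants: 29 (2S,3R,4R)-5,7-bis(benzyloxy)-2-[2-[(1S,4R)-4-[3-[(tert-butyldimethylsilyl)oxy]prop-1-en-2-yl]-2,2-dimethylcyclobutyl]ethyl]-2-methyl-4-phenyl-3-[(phenylsulfonyl)methyl]chromane
Product: 30 (2S,3R,4R)-5,7-bis(benzyloxy)-2-[2-[(1S,4R)-4-(3-hydroxyprop-1-en-2-yl)-2,2-dimethylcyclobutyl]ethyl]-2-methyl-4-phenyl-3-[(phenylsulfonyl)methyl]chromane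
Conditions: HF·pyridine, pyridine, THF, 0 → 23 °C
Reagents that add atoms: none
Why: Fluoride-induced cleavage of the primary silyl ether under buffered conditions that should not touch the alkene or the tertiary aryl ether.

Step 19
Reactants: 30 (2S,3R,4R)-5,7-bis(benzyloxy)-2-[2-[(1S,4R)-4-(3-hydroxyprop-1-en-2-yl)-2,2-dimethylcyclobutyl]ethyl]-2-methyl-4-phenyl-3-[(phenylsulfonyl)methyl]chromane
Product: 31 (2S,3R,4R)-5,7-bis(benzyloxy)-2-[2-[(1S,4R)-4-(3-bromoprop-1-en-2-yl)-2,2-dimethylcyclobutyl]ethyl]-2-methyl-4-phenyl-3-[(phenylsulfonyl)methyl]chromane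
Conditions: CBr4, PPh3, CH2Cl2, 0 °C
Reagents that add atoms: carbon tetrabromide, BrC(Br)(Br)Br
Why: Appel bromination of the primary allylic alcohol under neutral conditions.

Step 20
Reactants: 31 (2S,3R,4R)-5,7-bis(benzyloxy)-2-[2-[(1S,4R)-4-(3-bromoprop-1-en-2-yl)-2,2-dimethylcyclobutyl]ethyl]-2-methyl-4-phenyl-3-[(phenylsulfonyl)methyl]chromane
Product: 32 tetracyclic sulfone: the ring system of the target without the two formyl groups, both phenols as benzyl ethers, phenylsulfonyl on C6 of the nine-membered ring, (1S,4S,5R,9R,1′R), both C6 epimers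
Conditions: KN(SiMe3)2 (1.2 equiv), THF, −78 → 0 °C, slow addition, 0.002 M
Reagents that add atoms: none
Why: Intramolecular alkylation of an α-sulfonyl carbanion by an allylic bromide under high dilution; attack at C7 (SN2) and at C13 (SN2′) give the same nine-membered ring because the two termini of the 2-substituted allyl unit are equivalent, and the trans arms on the pyran and on the cyclobutane pre-orient the chain.

Step 21
Reactants: 32 tetracyclic sulfone with benzyl ethers and C6 phenylsulfonyl group
Product: 33 tetracyclic diol: the target without its two formyl groups (5,7-dihydroxychroman), (1S,4S,5R,9R,1′R)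
Conditions: Na, NH3(l)/THF, −78 °C, 15 min; then solid NH4Cl
Reagents that add atoms: none
Why: Dissolving-metal reduction: electron transfer cleaves the C6–S bond (the carbanion is protonated by ammonia) and both benzylic C–O bonds in one operation; without an alcohol the isolated alkene, the phenyl ring and the aryl ether to C4 should not be reduced.

Step 22
Reactants: 33 tetracyclic diol (5,7-dihydroxychroman)
Product: 35 psidial A, (1S,4S,5R,9R,1′R), via bis-iminium salt 34 (not isolated)
Conditions: POCl3 (6 equiv), DMF (12 equiv), MeCN, 0 → 23 °C; then H2O, 50 °C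
Reagents that add atoms: N,N-dimethylformamide, CN(C)C=O; water, O
Why: Double Vilsmeier–Haack formylation: the only two free aromatic positions are each ortho or para to all three oxygen substituents, the chloroiminium ion is too weak an electrophile for the unactivated alkene, and hydrolysis gives the two aldehydes hydrogen-bonded to the phenols.

## Compound list

1 | 2,2-dimethylcyclopentane-1,3-dione | CC1(C)C(=O)CCC1=O | starting material
2 | 5,5-dimethyl-4-oxocyclopent-1-en-1-yl trifluoromethanesulfonate | CC1(C)C(=O)CC=C1OS(=O)(=O)C(F)(F)F | intermediate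
3 | methyl 5,5-dimethyl-4-oxocyclopent-1-ene-1-carboxylate | COC(=O)C1=CCC(=O)C1(C)C | intermediate
4 | 2-bromoprop-2-en-1-ol | OCC(Br)=C | starting material
5 | [(2-bromoprop-2-en-1-yl)oxy](tert-butyl)dimethylsilane | C=C(Br)CO[Si](C)(C)C(C)(C)C | intermediate
6 | tert-butyldimethyl{[2-(4,4,5,5-tetramethyl-1,3,2-dioxaborolan-2-yl)prop-2-en-1-yl]oxy}silane | C=C(CO[Si](C)(C)C(C)(C)C)B1OC(C)(C)C(C)(C)O1 | intermediate
7 | methyl (1R,5R)-5-[3-[(tert-butyldimethylsilyl)oxy]prop-1-en-2-yl]-2,2-dimethyl-3-oxocyclopentane-1-carboxylate (cis keto ester, not isolated) | C1C(=O)C(C)(C)[C@H](C(=O)OC)[C@@H]1C(=C)CO[Si](C)(C)C(C)(C)C | intermediate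
8 | methyl (1S,5R)-5-[3-[(tert-butyldimethylsilyl)oxy]prop-1-en-2-yl]-2,2-dimethyl-3-oxocyclopentane-1-carboxylate | C1C(=O)C(C)(C)[C@@H](C(=O)OC)[C@@H]1C(=C)CO[Si](C)(C)C(C)(C)C | intermediate
9 | 4-(trifluoroacetyl) derivative of 8, C1 and C5 as in 8, C4 epimers or enol (not isolated) | O=C(C1C(=O)C(C)(C)[C@@H](C(=O)OC)[C@@H]1C(=C)CO[Si](C)(C)C(C)(C)C)C(F)(F)F | intermediate
10 | methyl (1S,5R)-5-[3-[(tert-butyldimethylsilyl)oxy]prop-1-en-2-yl]-4-diazo-2,2-dimethyl-3-oxocyclopentane-1-carboxylate | [N-]=[N+]=C1C(=O)C(C)(C)[C@@H](C(=O)OC)[C@@H]1C(=C)CO[Si](C)(C)C(C)(C)C | intermediate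
11 | methyl (1S,4R)-4-[3-[(tert-butyldimethylsilyl)oxy]prop-1-en-2-yl]-2,2-dimethyl-3-(oxomethylidene)cyclobutane-1-carboxylate (ketene, not isolated) | O=C=C1C(C)(C)[C@@H](C(=O)OC)[C@@H]1C(=C)CO[Si](C)(C)C(C)(C)C | intermediate
12 | (1R,3S,4R)-4-[3-[(tert-butyldimethylsilyl)oxy]prop-1-en-2-yl]-3-(methoxycarbonyl)-2,2-dimethylcyclobutane-1-carboxylic acid | OC(=O)[C@H]1C(C)(C)[C@@H](C(=O)OC)[C@@H]1C(=C)CO[Si](C)(C)C(C)(C)C | intermediate
13 | 2-thioxopyridin-1(2H)-yl ester of 12 at the C10 carboxyl, ring configuration as in 12 (Barton ester, not isolated) | S=C1C=CC=CN1OC(=O)[C@H]1C(C)(C)[C@@H](C(=O)OC)[C@@H]1C(=C)CO[Si](C)(C)C(C)(C)C | intermediate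
14 | methyl (1S,4R)-4-[3-[(tert-butyldimethylsilyl)oxy]prop-1-en-2-yl]-2,2-dimethylcyclobutane-1-carboxylate | C1C(C)(C)[C@@H](C(=O)OC)[C@@H]1C(=C)CO[Si](C)(C)C(C)(C)C | intermediate
15 | 1-[(1S,4R)-4-[3-[(tert-butyldimethylsilyl)oxy]prop-1-en-2-yl]-2,2-dimethylcyclobutyl]-2-(trimethylsilyl)ethan-1-one (not isolated) | C1C(C)(C)[C@@H](C(=O)C[Si](C)(C)C)[C@@H]1C(=C)CO[Si](C)(C)C(C)(C)C | intermediate
16 | 1-[(1S,4R)-4-[3-[(tert-butyldimethylsilyl)oxy]prop-1-en-2-yl]-2,2-dimethylcyclobutyl]ethan-1-one | C1C(C)(C)[C@@H](C(C)=O)[C@@H]1C(=C)CO[Si](C)(C)C(C)(C)C | intermediate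
17 | 5,7-dihydroxy-2H-chromen-2-one | Oc1cc(O)c2ccc(=O)oc2c1 | starting material
18 | 5,7-bis(benzyloxy)-2H-chromen-2-one | O=c1ccc2c(OCc3ccccc3)cc(OCc3ccccc3)cc2o1 | intermediate
19 | phenylboronic acid | OB(O)c1ccccc1 | starting material
20 | (4R)-5,7-bis(benzyloxy)-4-phenylchroman-2-one | O=C1C[C@H](c2ccccc2)c2c(OCc3ccccc3)cc(OCc3ccccc3)cc2O1 | intermediate
21 | (3S,4R)-5,7-bis(benzyloxy)-4-phenyl-3-[(phenylsulfanyl)methyl]chroman-2-one | O=C1[C@@H](CSc2ccccc2)[C@H](c2ccccc2)c2c(OCc3ccccc3)cc(OCc3ccccc3)cc2O1 | intermediate
22 | (3S,4R)-5,7-bis(benzyloxy)-4-phenyl-3-[(phenylsulfonyl)methyl]chroman-2-one | O=C1[C@@H](CS(=O)(=O)c2ccccc2)[C@H](c2ccccc2)c2c(OCc3ccccc3)cc(OCc3ccccc3)cc2O1 | intermediate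
23 | (3S,4R)-5,7-bis(benzyloxy)-2-methylidene-4-phenyl-3-[(phenylsulfonyl)methyl]chromane (not isolated) | C=C1[C@@H](CS(=O)(=O)c2ccccc2)[C@H](c2ccccc2)c2c(OCc3ccccc3)cc(OCc3ccccc3)cc2O1 | intermediate
24 | (4R)-5,7-bis(benzyloxy)-2-methyl-4-phenyl-3-[(phenylsulfonyl)methyl]-4H-chromene | CC1=C(CS(=O)(=O)c2ccccc2)[C@H](c2ccccc2)c2c(OCc3ccccc3)cc(OCc3ccccc3)cc2O1 | intermediate
25 | (3R,4R)-5,7-bis(benzyloxy)-2-methoxy-2-methyl-4-phenyl-3-[(phenylsulfonyl)methyl]chromane (both C2 anomers) | COC1(C)[C@H](CS(=O)(=O)c2ccccc2)[C@H](c2ccccc2)c2c(OCc3ccccc3)cc(OCc3ccccc3)cc2O1 | intermediate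
26 | {[1-[(1S,4R)-4-[3-[(tert-butyldimethylsilyl)oxy]prop-1-en-2-yl]-2,2-dimethylcyclobutyl]ethenyl]oxy}trimethylsilane (not isolated) | C1C(C)(C)[C@@H](C(=C)O[Si](C)(C)C)[C@@H]1C(=C)CO[Si](C)(C)C(C)(C)C | intermediate
27 | 2-[(2S,3R,4R)-5,7-bis(benzyloxy)-2-methyl-4-phenyl-3-[(phenylsulfonyl)methyl]chroman-2-yl]-1-[(1S,4R)-4-[3-[(tert-butyldimethylsilyl)oxy]prop-1-en-2-yl]-2,2-dimethylcyclobutyl]ethan-1-one | O=S(=O)(c1ccccc1)C[C@@H]1[C@H](c2ccccc2)c2c(OCc3ccccc3)cc(OCc3ccccc3)cc2O[C@@]1(C)CC(=O)[C@H]1[C@H](C(=C)CO[Si](C)(C)C(C)(C)C)CC1(C)C | intermediate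
28 | 4-methylbenzenesulfonohydrazone of 27 at the C2 ketone, stereocentres as in 27 (not isolated) | O=S(=O)(c1ccccc1)C[C@@H]1[C@H](c2ccccc2)c2c(OCc3ccccc3)cc(OCc3ccccc3)cc2O[C@@]1(C)CC(=NNS(=O)(=O)c1ccc(C)cc1)[C@H]1[C@H](C(=C)CO[Si](C)(C)C(C)(C)C)CC1(C)C | intermediate
29 | (2S,3R,4R)-5,7-bis(benzyloxy)-2-[2-[(1S,4R)-4-[3-[(tert-butyldimethylsilyl)oxy]prop-1-en-2-yl]-2,2-dimethylcyclobutyl]ethyl]-2-methyl-4-phenyl-3-[(phenylsulfonyl)methyl]chromane | O=S(=O)(c1ccccc1)C[C@@H]1[C@H](c2ccccc2)c2c(OCc3ccccc3)cc(OCc3ccccc3)cc2O[C@@]1(C)CC[C@H]1[C@H](C(=C)CO[Si](C)(C)C(C)(C)C)CC1(C)C | intermediate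
30 | (2S,3R,4R)-5,7-bis(benzyloxy)-2-[2-[(1S,4R)-4-(3-hydroxyprop-1-en-2-yl)-2,2-dimethylcyclobutyl]ethyl]-2-methyl-4-phenyl-3-[(phenylsulfonyl)methyl]chromane | O=S(=O)(c1ccccc1)C[C@@H]1[C@H](c2ccccc2)c2c(OCc3ccccc3)cc(OCc3ccccc3)cc2O[C@@]1(C)CC[C@H]1[C@H](C(=C)CO)CC1(C)C | intermediate
31 | (2S,3R,4R)-5,7-bis(benzyloxy)-2-[2-[(1S,4R)-4-(3-bromoprop-1-en-2-yl)-2,2-dimethylcyclobutyl]ethyl]-2-methyl-4-phenyl-3-[(phenylsulfonyl)methyl]chromane | O=S(=O)(c1ccccc1)C[C@@H]1[C@H](c2ccccc2)c2c(OCc3ccccc3)cc(OCc3ccccc3)cc2O[C@@]1(C)CC[C@H]1[C@H](C(=C)CBr)CC1(C)C | intermediate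
32 | tetracyclic sulfone: ring system of the target without the two formyl groups, both phenols as benzyl ethers, phenylsulfonyl on C6, (1S,4S,5R,9R,1′R), both C6 epimers | C=C1CC(S(=O)(=O)c3ccccc3)[C@@H]2[C@H](c3ccccc3)c3c(OCc4ccccc4)cc(OCc4ccccc4)cc3O[C@@]2(C)CC[C@H]2[C@H]1CC2(C)C | intermediate
33 | tetracyclic diol: the target without its two formyl groups, (1S,4S,5R,9R,1′R) | C=C1CC[C@@H]2[C@H](c3ccccc3)c3c(O)cc(O)cc3O[C@@]2(C)CC[C@H]2[C@H]1CC2(C)C | intermediate
34 | bis(N,N-dimethyliminium) dichloride of 35 (both CHO carbons as CH=NMe2+), stereocentres as in 35 (not isolated) | C=C1CC[C@@H]2[C@H](c3ccccc3)c3c(O)c(C=[N+](C)C)c(O)c(C=[N+](C)C)c3O[C@@]2(C)CC[C@H]2[C@H]1CC2(C)C.[Cl-].[Cl-] | intermediate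
35 | psidial A, (1S,4S,5R,9R,1′R) in caryophyllane numbering | C=C1CC[C@@H]2[C@H](c3ccccc3)c3c(O)c(C=O)c(O)c(C=O)c3O[C@@]2(C)CC[C@H]2[C@H]1CC2(C)C | target

## Step count and least certain steps

Total: 22 steps. Longest linear sequence: 14 steps (1, 2, 5–9, 16–22) from 1. The boronate branch adds steps 3–4 and the chroman branch steps 10–15.

Step 7 (key step). The contraction itself is well precedented. The most likely loss is after it: water in dioxane is a modest trap for the strained ketene, so ketene dimerisation or acylation of the product acid can compete, and a 1,2-hydrogen shift from C9 in the excited state would give a cyclopentenone. The fallback sets out from 10 and captures the ketene with a stronger, acidic oxygen nucleophile in dry medium. Irradiation in THF with N-hydroxyphthalimide (3 equiv) should give the 1,3-dioxoisoindolin-2-yl ester at the C10 carboxyl, F1. Its reductive decarboxylation under visible light (Ru(2,2′-bipyridine)3Cl2 as catalyst, 1-benzyl-1,4-dihydronicotinamide, t-BuSH) returns to the route at 14, bypassing 12 and 13.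

Step 5. The alkenyl group is α-branched and carries a bulky silyloxymethyl arm, and the acceptor is a trisubstituted cyclic enoate. Slow insertion would let protodeboronation win and would erode the enantioselectivity. The fallback sets out from 3 and uses the smaller isopropenylboronic acid pinacol ester under the same rhodium/diene catalysis, followed by the same methoxide equilibration, to give methyl (1S,5R)-2,2-dimethyl-3-oxo-5-(prop-1-en-2-yl)cyclopentane-1-carboxylate F2. Allylic oxidation of the isopropenyl methyl group (SeO2 as catalyst, t-BuOOH, CH2Cl2) gives methyl (1S,5R)-5-(3-hydroxyprop-1-en-2-yl)-2,2-dimethyl-3-oxocyclopentane-1-carboxylate F3, and silylation (TBSCl, imidazole) returns to the route at 8.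

Step 16. The tertiary oxocarbenium ion can lose the C5 proton back to 24 faster than it is captured at the hindered C4. That would consume the ketal and scramble C5 through the enol ether, and both effects erode the facial control on which C4 and C5 depend. The fallback sets out from 24 and 16 and omits the ketal. Compound 24 is protonated with one equivalent of HN(SO2CF3)2 in CH2Cl2 at −78 °C, so that any enol ether re-formed is protonated again (anti to the phenyl group), and 26 is then added. The route is rejoined at 27 with no new compound.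

Step 17. The C2 ketone is flanked by a cyclobutyl CH and a neopentyl-type CH2, so hydrazone formation may be slow, and prolonged heating invites β-elimination of the C4 aryloxide (retro-oxa-Michael). The fallback sets out from 27. NaBH4 in MeOH/THF gives the C2 alcohol F4 (both epimers), and phenyl chlorothionoformate with pyridine and DMAP gives the O-phenyl thionocarbonate F5. Barton–McCombie reduction (n-Bu3SnH, AIBN, catalytic PhSeSePh so that the benzeneselenol formed in situ quenches the cyclobutylcarbinyl radical before it opens) returns to the route at 29.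

Step 20. End-to-end closure of a nine-membered ring is slow, so intermolecular alkylation to oligomers is the likely competitor even at high dilution. The fallback sets out from 30 and uses a faster electrophile. MnO2 oxidation gives the 2-substituted acrolein F6. Addition of the sulfonyl carbanion to the aldehyde (KN(SiMe3)2, THF, −78 °C, high dilution), with in situ acylation of the alkoxide by methyl chloroformate, gives the cyclic allylic methyl carbonate F7. Palladium-catalysed formate reduction (Pd(OAc)2, n-Bu3P, HCO2NH4), which delivers hydride to the more substituted terminus of the allyl unit and so leaves the exocyclic methylene, returns to the route at 32.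

Step 22. The first iminium group deactivates the ring, so the reaction may stop after one formylation. The fallback sets out from 33 and uses magnesium phenoxide-directed ortho-formylation with paraformaldehyde (MgCl2, Et3N, MeCN, reflux), which works through the phenoxide rather than through an external electrophile and needs no acid. It returns to the route at 35 with no new compound.

## Further compounds

F1 | step 7 | 1,3-dioxoisoindolin-2-yl ester of 12 at the C10 carboxyl, ring configuration as in 12 | O=C(ON1C(=O)c2ccccc2C1=O)[C@H]1C(C)(C)[C@@H](C(=O)OC)[C@@H]1C(=C)CO[Si](C)(C)C(C)(C)C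
F2 | step 5 | methyl (1S,5R)-2,2-dimethyl-3-oxo-5-(prop-1-en-2-yl)cyclopentane-1-carboxylate | C1C(=O)C(C)(C)[C@@H](C(=O)OC)[C@@H]1C(C)=C
F3 | step 5 | methyl (1S,5R)-5-(3-hydroxyprop-1-en-2-yl)-2,2-dimethyl-3-oxocyclopentane-1-carboxylate | C1C(=O)C(C)(C)[C@@H](C(=O)OC)[C@@H]1C(=C)CO
F0 | step 16 | none | none
F4 | step 17 | C2 alcohol from reduction of 27, both C2 epimers, other stereocentres as in 27 | O=S(=O)(c1ccccc1)C[C@@H]1[C@H](c2ccccc2)c2c(OCc3ccccc3)cc(OCc3ccccc3)cc2O[C@@]1(C)CC(O)[C@H]1[C@H](C(=C)CO[Si](C)(C)C(C)(C)C)CC1(C)C
F5 | step 17 | O-phenyl thionocarbonate of F4 | O=S(=O)(c1ccccc1)C[C@@H]1[C@H](c2ccccc2)c2c(OCc3ccccc3)cc(OCc3ccccc3)cc2O[C@@]1(C)CC(OC(=S)Oc1ccccc1)[C@H]1[C@H](C(=C)CO[Si](C)(C)C(C)(C)C)CC1(C)C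
F6 | step 20 | 2-substituted acrolein from oxidation of 30, stereocentres as in 30 | O=S(=O)(c1ccccc1)C[C@@H]1[C@H](c2ccccc2)c2c(OCc3ccccc3)cc(OCc3ccccc3)cc2O[C@@]1(C)CC[C@H]1[C@H](C(=C)C=O)CC1(C)C
F7 | step 20 | cyclised C7 methyl carbonate with C6 phenylsulfonyl group, (1S,4S,5R,9R,1′R), C6 and C7 epimers | C=C1C(OC(=O)OC)C(S(=O)(=O)c3ccccc3)[C@@H]2[C@H](c3ccccc3)c3c(OCc4ccccc4)cc(OCc4ccccc4)cc3O[C@@]2(C)CC[C@H]2[C@H]1CC2(C)C
F0 | step 22 | none | none
A1 | alternative 1 | thirteen-membered aryl enol ether macrocycle with C5=C1′ diarylalkene and C8 dioxolane, (1S,9R), alkene geometry left open | C=C1CC[C@H]2[C@@H](CC2(C)C)C2(OCCO2)CCC=C(c2ccccc2)c2c(OC)cc(OC)cc2O1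
A2 | alternative 1 | tetracyclic dimethoxychroman with C8 dioxolane, (1S,4S,5R,9R,1′R) | C1COC2(O1)CC[C@@H]1[C@H](c3ccccc3)c3c(OC)cc(OC)cc3O[C@@]1(C)CC[C@H]1[C@H]2CC1(C)C
A3 | alternative 2 | cis-fused 6,6-dimethylbicyclo[3.2.0]heptan-2-ol bearing a 2-vinyl group and a cis 3-[(E)-4-silyloxybut-2-en-2-yl] group | C=C[C@@]1(O)[C@@H](/C(C)=C/CO[Si](C)(C)C(C)(C)C)C[C@H]2[C@@H]1CC2(C)C
A4 | alternative 2 | cis-fused bicyclo[7.2.0]undecenone with Z C3=C4 alkene and C5 silyloxymethyl group | O=C1CC[C@H](CO[Si](C)(C)C(C)(C)C)/C(C)=C\C[C@H]2[C@@H]1CC2(C)C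
A5 | alternative 3 | seco-diene: 2-vinyl dimethoxychroman linked through C5–C6–C7–C8(=O) to the 2-vinylcyclobutane, stereocentres as in A6 | C=C[C@H]1[C@@H](CC1(C)C)C(=O)CC[C@@H]1[C@H](c2ccccc2)c2c(OC)cc(OC)cc2O[C@@]1(C)C=C
A6 | alternative 3 | tetracyclic Z-C2=C3 cyclononenone, dimethoxychroman, (1S,4S,5R,9R,1′R) | O=C1CC[C@@H]2[C@H](c3ccccc3)c3c(OC)cc(OC)cc3O[C@@]2(C)/C=C\[C@H]2[C@H]1CC2(C)C
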